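## Retrosynthetic overview

1. Ring numbering: C1–C10 around the carbocycle (C1–C2 oxirane, C3 carbinol, C4(CH3)=C5, C6–O and C7 shared with the cis-fused γ-lactone C7–C11(=C13H2)–C12(=O)–O6, C8 angelate, C9H2, C10 tertiary carbinol). The strategy rests on the C1–C2 oxirane lying between C3, which can be carried as a ketone whose other flank is the C4=C5 alkene, and the fully substituted C10: C2 is then the only enolisable carbon of a chloromethyl ketone and C1 a non-enolisable α-alkoxy aldehyde.
2. Key disconnection: the C1–C2 and O–C2 bonds of the oxirane are undone together (Darzens retron), which opens the ten-membered ring to seco chloroketone aldehyde 25; after it only C3 reduction, C11 methylenation, the C8 angelate and deprotections remain.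
3. 25 comes from (Z)-alkenyl iodide lactone 22 (C3 and C2 added by Stille coupling, then chlorination); the (Z)-C4=C5 iodide comes from trans-hydroalumination/iodination of a C6 propargylic alcohol, the lactone from oxidative cleavage of a C7 allyl group.
4. Stereocentres: C10 from Sharpless epoxidation of 1; C7 and C8 from an Evans syn aldol of imide 9 with aldehyde 6; C6 from a catalyst-controlled ynone reduction; C1 and C2 in the key step; C3 by chelation-controlled reduction.
5. Ring order: γ-lactone first (lactol in step 13, oxidised in step 14), then the ten-membered carbocycle and the oxirane in one step (step 16).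

Key step: step 16

Remark on the chemistry: the given SMILES encodes a cis-fused C6/C7 γ-lactone and a (4Z)-alkene, and the route is built for exactly this isomer; C8 is carried as a triethylsilyl ether and C3 later as a tert-butyldimethylsilyl ether so that the two hydroxyls can be unmasked separately.

## Route

Step 1
Reactants: 1 2-methylprop-2-en-1-ol
Product: 2 (S)-(2-methyloxiran-2-yl)methanol
Conditions: Ti(OiPr)4 (5 mol%), L-(+)-diisopropyl tartrate (6 mol%), cumene hydroperoxide, 4 Å MS, CH2Cl2, −20 °C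
Reagents that add atoms: cumene hydroperoxide, CC(C)(OO)c1ccccc1
Why: Sharpless asymmetric epoxidation of an allylic alcohol, in which the L-(+)-tartrate complex delivers oxygen to the face that gives the (S)-epoxide and so sets C10.

Step 2
Reactants: 2 (S)-(2-methyloxiran-2-yl)methanol; 3 vinylmagnesium bromide (3 equiv)
Product: 4 (R)-2-methylpent-4-ene-1,2-diol
Conditions: CuI (10 mol%), THF, −30 to 0 °C
Reagents that add atoms: none
Why: Copper-catalysed Grignard opening of the epoxide at its unsubstituted CH2 (C9) after the first equivalent has deprotonated the hydroxyl; the C10–O bond is not touched, so the configuration is kept.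

Step 3
Reactants: 4 (R)-2-methylpent-4-ene-1,2-diol
Product: 5 (4R)-2-(4-methoxyphenyl)-4-methyl-4-(prop-2-en-1-yl)-1,3-dioxolane (both epimers at the acetal carbon)
Conditions: 4-MeOC6H4CH(OMe)2, PPTS (cat.), CH2Cl2, rt
Reagents that add atoms: 4-methoxybenzaldehyde dimethyl acetal, COc1ccc(cc1)C(OC)OC
Why: Acid-catalysed transacetalisation ties O10 and O1 into a p-methoxybenzylidene acetal that masks both hydroxyls and already carries the later PMB group; the acetal epimers converge in step 11.

Step 4
Reactants: 5 the allyl dioxolane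
Product: 6 2-[(4R)-2-(4-methoxyphenyl)-4-methyl-1,3-dioxolan-4-yl]acetaldehyde
Conditions: OsO4 (2 mol%), NaIO4, 2,6-lutidine, dioxane/H2O, rt
Reagents that add atoms: osmium tetroxide, O=[Os](=O)(=O)=O, re-formed by sodium periodate, [Na+].[O-]I(=O)(=O)=O
Why: Lemieux–Johnson oxidative cleavage of the terminal alkene gives the C8 aldehyde under buffered conditions that leave the acetal intact.

Step 5
Reactants: 7 (R)-4-benzyl-1,3-oxazolidin-2-one; 8 pent-4-enoyl chloride
Product: 9 (R)-4-benzyl-3-(pent-4-enoyl)-1,3-oxazolidin-2-one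
Conditions: Et3N, DMAP (cat.), CH2Cl2, 0 °C to rt
Reagents that add atoms: none
Why: DMAP-catalysed N-acylation of the oxazolidinone gives the imide whose α-carbon becomes C7 and whose allyl group is the masked C11–C12 lactone arm.

Step 6
Reactants: 9 the pentenoyl imide; 6 the dioxolanyl acetaldehyde
Product: 11 Evans syn aldol adduct (2R,3S in the acyl chain), via dibutylboron (Z)-enolate 10 (not isolated)
Conditions: Bu2BOTf, Et3N, CH2Cl2, −78 to 0 °C; then 6, −78 to 0 °C; H2O2, MeOH, pH 7 buffer
Reagents that add atoms: none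
Why: Evans syn-aldol addition through a Zimmerman–Traxler chair in which the (R)-benzyl auxiliary shields one face of the (Z)-boron enolate, which sets C7 and C8 (allyl and hydroxyl syn) independently of the remote C10 centre.

Step 7
Reactants: 11 the aldol adduct
Product: 12 (2R,3S)-3-hydroxy-N-methoxy-4-[(4R)-2-(4-methoxyphenyl)-4-methyl-1,3-dioxolan-4-yl]-N-methyl-2-(prop-2-en-1-yl)butanamide
Conditions: MeONHMe·HCl, AlMe3, THF, −20 to 0 °C
Reagents that add atoms: N,O-dimethylhydroxylamine hydrochloride, CNOC.Cl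
Why: Aluminium amide transamidation of the imide (assisted by the free β-hydroxyl) gives the Weinreb amide and releases the auxiliary without touching C7.

Step 8
Reactants: 12 the hydroxy Weinreb amide
Product: 13 the C8 triethylsilyl ether of 12
Conditions: Et3SiCl, imidazole, DMF, rt
Reagents that add atoms: chlorotriethylsilane, CC[Si](Cl)(CC)CC
Why: Standard silylation; the triethylsilyl group blocks O8 from lactonising onto C12 later and can be removed in step 20 in the presence of a tert-butyldimethylsilyl ether.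

Step 9
Reactants: 13 the silylated Weinreb amide; 14 prop-1-yn-1-ylmagnesium bromide
Product: 15 (5R,6S)-7-[(4R)-2-(4-methoxyphenyl)-4-methyl-1,3-dioxolan-4-yl]-5-(prop-2-en-1-yl)-6-(triethylsilyloxy)hept-2-yn-4-one (C6 ynone)
Conditions: THF, 0 °C; NH4Cl (aq)
Reagents that add atoms: none
Why: Weinreb ketone synthesis, in which the chelated tetrahedral adduct prevents over-addition, gives the ynone that carries C5, C4 and the C4 methyl.

Step 10
Reactants: 15 the ynone
Product: 16 the C6 propargylic alcohol (C6–OH anti to C8–OSiEt3)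
Conditions: Ru[(R,R)-TsDPEN](p-cymene) (5 mol%), i-PrOH, rt
Reagents that add atoms: none
Why: Noyori asymmetric transfer hydrogenation of an alkynyl ketone under catalyst control; with the (R,R)-ligand (alkynyl in the place the aryl group takes in the usual model) hydride should add to the face that gives the required C6 carbinol, overriding the weak bias of C7.

Step 11
Reactants: 16 the propargylic alcohol
Product: 17 the O10 p-methoxybenzyl ether with free C1 and C6 hydroxyls
Conditions: i-Bu2AlH (5 equiv), CH2Cl2, −78 to 0 °C; KNaC4H4O6 (aq)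
Reagents that add atoms: none
Why: Reductive opening of the p-methoxybenzylidene acetal: aluminium binds the less hindered primary O1, that C–O bond breaks and hydride reduces the oxocarbenium ion, so the PMB group ends on the tertiary O10 and C1–OH is set free.

Step 12
Reactants: 17 the propargylic diol
Product: 19 (Z)-alkenyl iodide diol, via cyclic alkenylaluminate 18 (not isolated)
Conditions: NaAlH2(OCH2CH2OMe)2, THF, 0 °C to rt; then EtOAc; then I2, −78 to 0 °C
Reagents that add atoms: iodine, II
Why: Hydroxyl-directed trans-hydroalumination of the propargylic alkoxide puts aluminium on C4 cis to C6 in a five-membered aluminate, and iodinolysis with retention gives the (Z)-iodide that fixes the C4=C5 geometry.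

Step 13
Reactants: 19 the (Z)-alkenyl iodide diol
Product: 21 five-membered lactol (both anomers), via hydroxy aldehyde 20 (not isolated)
Conditions: OsO4 (2 mol%), NaIO4, 2,6-lutidine, dioxane/H2O, rt
Reagents that add atoms: osmium tetroxide, O=[Os](=O)(=O)=O, re-formed by sodium periodate, [Na+].[O-]I(=O)(=O)=O
Why: Lemieux–Johnson cleavage of the terminal alkene (the deactivated, trisubstituted iodoalkene is left alone) gives the C12 aldehyde, which closes on O6 to the five-membered lactol because O8 is silylated.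

Step 14
Reactants: 21 the lactol
Product: 22 (Z)-alkenyl iodide γ-lactone with C1 aldehyde
Conditions: TEMPO (30 mol%), PhI(OAc)2 (4 equiv), CH2Cl2, rt
Reagents that add atoms: none
Why: Oxoammonium oxidation (TEMPO with PhI(OAc)2) converts the lactol into the cis-fused γ-lactone and the primary C1 alcohol into the non-enolisable aldehyde in one operation.

Step 15
Reactants: 22 the iodo lactone aldehyde; 23 tributyl(1-ethoxyvinyl)stannane
Product: 25 seco chloroketone aldehyde (key-step precursor), via 2-ethoxy diene 24 (not isolated)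
Conditions: Pd2(dba)3 (5 mol%), AsPh3, CuI, DMF, 40 °C; filtration through Et3N-deactivated silica; then NCS, NaHCO3, THF/H2O, 0 °C
Reagents that add atoms: N-chlorosuccinimide, O=C1CCC(=O)N1Cl; water, O
Why: Stille coupling with retention of the (Z)-geometry gives the 2-ethoxy diene, whose enol ether is chlorinated at its CH2 terminus by NCS and hydrolysed to the chloromethyl ketone.

Step 16
Reactants: 25 seco chloroketone aldehyde
Product: 28 ten-membered cis-epoxy enone, via magnesium enolate 26 (not isolated), via chlorohydrin magnesium alkoxide 27 (not isolated)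
Conditions: MgBr2·OEt2 (5 equiv), i-Pr2NEt (10 equiv), CH2Cl2, slow addition of 25 to 0.002 M, 0 °C to rt
Reagents that add atoms: none
Why: Proposed new method: MgBr2 and i-Pr2NEt soft-enolise the chloromethyl ketone at C2 to the Z(O) enolate 26, C2 adds to the magnesium-bound C1 aldehyde to give aldolate 27, and the alkoxide then displaces chloride at C2 with inversion to give the oxirane. The closest known reactions are the intermolecular Darzens condensation of α-chloro ketones with aldehydes and magnesium halide/amine direct aldol additions; a ten-membered-ring version is not known. The carbocycle closes by a 10-(enolendo)-exo-trig aldol addition under high dilution and the oxirane by a 3-exo-tet substitution. C1 should be set by a Cram chelate in which magnesium bridges the aldehyde oxygen and the O10 PMB ether, so that C2 adds on the face flanked by the C10 methyl group and not by the C9 chain. C2 follows from C1, because the metal-bridged Z(O) enolate should give the syn aldolate (C1–O and C2–Cl syn), the only one whose anti-periplanar closure gives the cis-oxirane, and a reversible aldol step should funnel material through it. The step needs enolisation at C2 only (C1 has no α-hydrogen, C4 is sp2 and the lactone C11–H2 is far less acidic) and ring closure over oligomerisation (dilution, with the chelate and the (Z)-alkene bending the chain).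

Step 17
Reactants: 28 the cis-epoxy enone
Product: 29 the C3 alcohol (hydroxyl anti to the oxirane oxygen)
Conditions: Zn(BH4)2, Et2O, −20 °C
Reagents that add atoms: none
Why: Chelation-controlled 1,2-reduction of an α,β-epoxy ketone: zinc bridges the C3 carbonyl and the oxirane oxygen and hydride enters from the side away from C1, which should give the erythro (anti) epoxy alcohol of the target.

Step 18
Reactants: 29 the epoxy alcohol
Product: 30 the C3 tert-butyldimethylsilyl ether
Conditions: t-BuMe2SiOTf, 2,6-lutidine, CH2Cl2, −78 °C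
Reagents that add atoms: tert-butyldimethylsilyl trifluoromethanesulfonate, CC(C)(C)[Si](C)(C)OS(=O)(=O)C(F)(F)F
Why: Buffered silylation protects the allylic C3 hydroxyl (no alkoxide, hence no epoxide migration) so that only O8 is acylated in step 21.

Step 19
Reactants: 30 the bis-silyl ether lactone
Product: 34 α-methylene lactone, via lithium enolate 31 (not isolated), via Mannich base 32 (not isolated), via trimethylammonium iodide 33 (not isolated)
Conditions: LiN(i-Pr)2, THF, −78 °C; then CH2=NMe2+ I−, −78 °C to rt; then MeI, rt; then NaHCO3 (aq)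
Reagents that add atoms: Eschenmoser's salt, C=[N+](C)C.[I-]
Why: Eschenmoser α-methylenation: the kinetic C11 enolate undergoes a Mannich reaction with the iminium salt, and N-methylation followed by base-induced elimination of trimethylamine unveils the exocyclic C11=C13 alkene.

Step 20
Reactants: 34 the α-methylene lactone
Product: 35 the C8 alcohol
Conditions: HF·pyridine, pyridine, THF, 0 °C
Reagents that add atoms: none
Why: Buffered fluoride cleaves the triethylsilyl ether much faster than the hindered tert-butyldimethylsilyl ether, which frees O8 alone.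

Step 21
Reactants: 35 the C8 alcohol; 36 angelic acid [(Z)-2-methylbut-2-enoic acid]
Product: 38 C8 angelate, via mixed anhydride 37 (not isolated)
Conditions: 2,4,6-Cl3C6H2COCl, Et3N, toluene, rt; then 35, toluene, 75 °C
Reagents that add atoms: none
Why: Yamaguchi-type acylation through the 2,4,6-trichlorobenzoyl mixed anhydride, run without nucleophilic catalyst, should transfer the (Z)-2-methylbut-2-enoyl group without isomerisation to the tigloyl isomer.

Step 22
Reactants: 38 the angelate
Product: 39 the C10 tertiary alcohol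
Conditions: DDQ, CH2Cl2/pH 7 buffer, 0 °C
Reagents that add atoms: none
Why: Oxidative cleavage of the p-methoxybenzyl ether by DDQ (hydride abstraction, then hydrolysis of the oxocarbenium ion) frees O10 while silyl ether, epoxide, angelate and methylene lactone stay intact.

Step 23
Reactants: 39 the C3 silyl ether
Product: 40 CNP0351240.3 (target)
Conditions: HF·pyridine, pyridine, THF, 0 °C to rt
Reagents that add atoms: none
Why: Buffered fluoride desilylation of the allylic tert-butyldimethylsilyl ether releases the C3 hydroxyl and should give the target.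

## Compound list

1 | 2-methylprop-2-en-1-ol | C=C(C)CO | starting material
2 | (S)-(2-methyloxiran-2-yl)methanol | OC[C@]1(C)OC1 | intermediate
3 | vinylmagnesium bromide | C=C[Mg]Br | starting material
4 | (R)-2-methylpent-4-ene-1,2-diol | OC[C@](C)(O)CC=C | intermediate
5 | (4R)-2-(4-methoxyphenyl)-4-methyl-4-(prop-2-en-1-yl)-1,3-dioxolane, both acetal epimers | COc1ccc(cc1)C1OC[C@@](C)(CC=C)O1 | intermediate
6 | 2-[(4R)-2-(4-methoxyphenyl)-4-methyl-1,3-dioxolan-4-yl]acetaldehyde, both acetal epimers | COc1ccc(cc1)C1OC[C@@](C)(CC=O)O1 | intermediate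
7 | (R)-4-benzyl-1,3-oxazolidin-2-one | O=C1N[C@H](Cc2ccccc2)CO1 | starting material
8 | pent-4-enoyl chloride | C=CCCC(=O)Cl | starting material
9 | (R)-4-benzyl-3-(pent-4-enoyl)-1,3-oxazolidin-2-one | C=CCCC(=O)N1[C@H](Cc2ccccc2)COC1=O | intermediate
10 | dibutylboron (Z)-enolate of 9 (not isolated) | C=CC/C=C(\OB(CCCC)CCCC)N1[C@H](Cc2ccccc2)COC1=O | intermediate
11 | (4R)-4-benzyl-3-[(2R,3S)-3-hydroxy-4-[(4R)-2-(4-methoxyphenyl)-4-methyl-1,3-dioxolan-4-yl]-2-(prop-2-en-1-yl)butanoyl]-1,3-oxazolidin-2-one | C=CC[C@@H](C(=O)N1[C@H](Cc2ccccc2)COC1=O)[C@@H](O)C[C@]1(C)COC(c2ccc(OC)cc2)O1 | intermediate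
12 | (2R,3S)-3-hydroxy-N-methoxy-4-[(4R)-2-(4-methoxyphenyl)-4-methyl-1,3-dioxolan-4-yl]-N-methyl-2-(prop-2-en-1-yl)butanamide | C=CC[C@@H](C(=O)N(C)OC)[C@@H](O)C[C@]1(C)COC(c2ccc(OC)cc2)O1 | intermediate
13 | (2R,3S)-N-methoxy-4-[(4R)-2-(4-methoxyphenyl)-4-methyl-1,3-dioxolan-4-yl]-N-methyl-2-(prop-2-en-1-yl)-3-(triethylsilyloxy)butanamide | C=CC[C@@H](C(=O)N(C)OC)[C@@H](O[Si](CC)(CC)CC)C[C@]1(C)COC(c2ccc(OC)cc2)O1 | intermediate
14 | prop-1-yn-1-ylmagnesium bromide | CC#C[Mg]Br | starting material
15 | (5R,6S)-7-[(4R)-2-(4-methoxyphenyl)-4-methyl-1,3-dioxolan-4-yl]-5-(prop-2-en-1-yl)-6-(triethylsilyloxy)hept-2-yn-4-one | CC#CC(=O)[C@H](CC=C)[C@@H](O[Si](CC)(CC)CC)C[C@]1(C)COC(c2ccc(OC)cc2)O1 | intermediate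
16 | C6 propargylic alcohol from 15 (C6–OH anti to C8–OSiEt3, C7 allyl syn to C8–O; configuration as in the SMILES) | CC#C[C@H](O)[C@H](CC=C)[C@@H](O[Si](CC)(CC)CC)C[C@]1(C)COC(c2ccc(OC)cc2)O1 | intermediate
17 | acyclic propargylic diol: C1–OH, C10–OPMB (tertiary), C8–OSiEt3, C7 allyl, C6–OH, C5≡C4–CH3 | CC#C[C@H](O)[C@H](CC=C)[C@@H](O[Si](CC)(CC)CC)C[C@@](C)(OCc1ccc(OC)cc1)CO | intermediate
18 | cyclic alkenylaluminate (O6–Al–C4 five-membered ring, disodium salt; not isolated) | CC1=C[C@@H]([C@H](CC=C)[C@@H](O[Si](CC)(CC)CC)C[C@@](C)(OCc2ccc(OC)cc2)C[O-])O[Al-]1(OCCOC)OCCOC.[Na+].[Na+] | intermediate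
19 | (Z)-alkenyl iodide diol: as 17 with C5H=C4(I)CH3, iodine cis to C6 | C/C(I)=C/[C@H](O)[C@H](CC=C)[C@@H](O[Si](CC)(CC)CC)C[C@@](C)(OCc1ccc(OC)cc1)CO | intermediate
20 | hydroxy aldehyde: as 19 with C11H2–C12HO in place of the allyl group (not isolated) | C/C(I)=C/[C@H](O)[C@H](CC=O)[C@@H](O[Si](CC)(CC)CC)C[C@@](C)(OCc1ccc(OC)cc1)CO | intermediate
21 | lactol: cis-4,5-disubstituted tetrahydrofuran-2-ol on O6/C12, both anomers, with free C1–OH | C/C(I)=C/[C@@H]1OC(O)C[C@@H]1[C@@H](O[Si](CC)(CC)CC)C[C@@](C)(OCc2ccc(OC)cc2)CO | intermediate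
22 | (Z)-alkenyl iodide with cis-fused γ-lactone (O6–C12) and C1 aldehyde | C/C(I)=C/[C@@H]1OC(=O)C[C@@H]1[C@@H](O[Si](CC)(CC)CC)C[C@@](C)(OCc2ccc(OC)cc2)C=O | intermediate
23 | tributyl(1-ethoxyvinyl)stannane | CCCC[Sn](CCCC)(CCCC)C(=C)OCC | starting material
24 | 2-ethoxy diene: C2H2=C3(OEt)–C4(CH3)=C5H, (4Z) (not isolated) | C=C(OCC)/C(C)=C\[C@@H]1OC(=O)C[C@@H]1[C@@H](O[Si](CC)(CC)CC)C[C@@](C)(OCc2ccc(OC)cc2)C=O | intermediate
25 | seco chloroketone aldehyde: ClC2H2–C3(=O)–C4(CH3)=C5H (Z), cis γ-lactone at C6/C7, C8–OSiEt3, C10(CH3)(OPMB)–C1HO | ClCC(=O)/C(C)=C\[C@@H]1OC(=O)C[C@@H]1[C@@H](O[Si](CC)(CC)CC)C[C@@](C)(OCc2ccc(OC)cc2)C=O | intermediate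
26 | Z(O) bromomagnesium enolate of 25 at C2=C3 (not isolated) | Cl/C=C(\O[Mg]Br)/C(C)=C\[C@@H]1OC(=O)C[C@@H]1[C@@H](O[Si](CC)(CC)CC)C[C@@](C)(OCc2ccc(OC)cc2)C=O | intermediate
27 | ten-membered syn chlorohydrin (C1–O, C2–Cl) as its bromomagnesium alkoxide (not isolated) | C1C(=O)O[C@H]2/C=C(/C)C(=O)[C@H](Cl)[C@@H](O[Mg]Br)[C@](C)(OCc3ccc(OC)cc3)C[C@H](O[Si](CC)(CC)CC)[C@@H]12 | intermediate
28 | ten-membered cis-epoxy enone: C1–C2 cis-oxirane, C3 ketone, (4Z)-alkene, cis γ-lactone, C8–OSiEt3, C10–OPMB | C1C(=O)O[C@H]2/C=C(/C)C(=O)[C@H]3O[C@H]3[C@](C)(OCc4ccc(OC)cc4)C[C@H](O[Si](CC)(CC)CC)[C@@H]12 | intermediate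
29 | C3 alcohol of 28 (hydroxyl anti to the oxirane oxygen) | C1C(=O)O[C@H]2/C=C(/C)[C@@H](O)[C@H]3O[C@H]3[C@](C)(OCc4ccc(OC)cc4)C[C@H](O[Si](CC)(CC)CC)[C@@H]12 | intermediate
30 | C3 tert-butyldimethylsilyl ether of 29 | C1C(=O)O[C@H]2/C=C(/C)[C@@H](O[Si](C)(C)C(C)(C)C)[C@H]3O[C@H]3[C@](C)(OCc4ccc(OC)cc4)C[C@H](O[Si](CC)(CC)CC)[C@@H]12 | intermediate
31 | lithium enolate of lactone 30 at C11=C12 (not isolated) | C1=C(O[Li])O[C@H]2/C=C(/C)[C@@H](O[Si](C)(C)C(C)(C)C)[C@H]3O[C@H]3[C@](C)(OCc4ccc(OC)cc4)C[C@H](O[Si](CC)(CC)CC)[C@@H]12 | intermediate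
32 | Mannich base: C11 (dimethylamino)methyl lactone, C11 epimers (not isolated) | CN(C)CC1C(=O)O[C@H]2/C=C(/C)[C@@H](O[Si](C)(C)C(C)(C)C)[C@H]3O[C@H]3[C@](C)(OCc4ccc(OC)cc4)C[C@H](O[Si](CC)(CC)CC)[C@@H]12 | intermediate
33 | trimethylammonium iodide of 32 (not isolated) | C[N+](C)(C)CC1C(=O)O[C@H]2/C=C(/C)[C@@H](O[Si](C)(C)C(C)(C)C)[C@H]3O[C@H]3[C@](C)(OCc4ccc(OC)cc4)C[C@H](O[Si](CC)(CC)CC)[C@@H]12.[I-] | intermediate
34 | α-methylene lactone (C11=C13H2) with C3–OSiMe2t-Bu, C8–OSiEt3, C10–OPMB | C=C1C(=O)O[C@H]2/C=C(/C)[C@@H](O[Si](C)(C)C(C)(C)C)[C@H]3O[C@H]3[C@](C)(OCc4ccc(OC)cc4)C[C@H](O[Si](CC)(CC)CC)[C@@H]12 | intermediate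
35 | C8 alcohol of 34 | C=C1C(=O)O[C@H]2/C=C(/C)[C@@H](O[Si](C)(C)C(C)(C)C)[C@H]3O[C@H]3[C@](C)(OCc4ccc(OC)cc4)C[C@H](O)[C@@H]12 | intermediate
36 | angelic acid, (Z)-2-methylbut-2-enoic acid | C/C=C(/C)C(=O)O | starting material
37 | angelic 2,4,6-trichlorobenzoic anhydride (not isolated) | C/C=C(/C)C(=O)OC(=O)c1c(Cl)cc(Cl)cc1Cl | intermediate
38 | C8 angelate with C3–OSiMe2t-Bu and C10–OPMB | C=C1C(=O)O[C@H]2/C=C(/C)[C@@H](O[Si](C)(C)C(C)(C)C)[C@H]3O[C@H]3[C@](C)(OCc4ccc(OC)cc4)C[C@H](OC(=O)/C(C)=C\C)[C@@H]12 | intermediate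
39 | C8 angelate with C3–OSiMe2t-Bu and free C10–OH | C=C1C(=O)O[C@H]2/C=C(/C)[C@@H](O[Si](C)(C)C(C)(C)C)[C@H]3O[C@H]3[C@](C)(O)C[C@H](OC(=O)/C(C)=C\C)[C@@H]12 | intermediate
40 | CNP0351240.3: (1R,2R,3R,6S,7R,8S,10R; 4Z in the ring numbering of the overview) 1,2-epoxy-3,10-dihydroxy-6,12-olide 8-angelate | C=C1C(=O)O[C@H]2/C=C(/C)[C@@H](O)[C@H]3O[C@H]3[C@](C)(O)C[C@H](OC(=O)/C(C)=C\C)[C@@H]12 | target

## Step count and risks

Total: 23 steps. Longest linear sequence: 22 steps (steps 1–4 and 6–23, from 1 to 40; step 5 is the side branch).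

Steps most likely to fail:

1. Step 16 (Proposed new method). Intermolecular aldol oligomerisation may outrun the ten-membered closure, the ring may close through the anti aldolate to the trans-oxirane, or the sequence may stall at the chlorohydrin because the magnesium alkoxide is a weak nucleophile.

2. Step 17. The conformation of the macrocycle may override the zinc chelate, so that hydride is delivered to the wrong face of C3, and conjugate reduction of the enone may compete. Fallback, from 28 back to 29: the reduction (Zn(BH4)2 or NaBH4/CeCl3) is accepted as it comes and the C3-epimeric alcohol F1 is inverted by a Mitsunobu reaction (4-nitrobenzoic acid, PPh3, DIAD) to the 4-nitrobenzoate F2, which has the C3 configuration of 29. Brief methanolysis (K2CO3, MeOH, 0 °C) removes the ester and returns to 29.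

3. Step 21. The angeloyl group may isomerise to the tigloyl group during activation, and slow acylation of the hindered C8 hydroxyl leaves time for the lactone to migrate from O6 to O8. Fallback, from 35 back to 38: O8 is esterified at room temperature with 2-[bis(2,2,2-trifluoroethoxy)phosphoryl]propanoic acid (DCC, DMAP) to the phosphonate ester F3. A Still–Gennari olefination with acetaldehyde (KN(SiMe3)2, 18-crown-6, THF, −78 °C) then builds the (Z)-2-methylbut-2-enoate on the ester and returns to 38.

Further compounds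

F1 | step 17 | C3-epimeric epoxy alcohol (3-epi-29) | C1C(=O)O[C@H]2/C=C(/C)[C@H](O)[C@H]3O[C@H]3[C@](C)(OCc4ccc(OC)cc4)C[C@H](O[Si](CC)(CC)CC)[C@@H]12
F2 | step 17 | C3 4-nitrobenzoate with the configuration of 29 | C1C(=O)O[C@H]2/C=C(/C)[C@@H](OC(=O)c4ccc(cc4)[N+](=O)[O-])[C@H]3O[C@H]3[C@](C)(OCc5ccc(OC)cc5)C[C@H](O[Si](CC)(CC)CC)[C@@H]12
F3 | step 21 | C8 2-[bis(2,2,2-trifluoroethoxy)phosphoryl]propanoate of 35 | C=C1C(=O)O[C@H]2/C=C(/C)[C@@H](O[Si](C)(C)C(C)(C)C)[C@H]3O[C@H]3[C@](C)(OCc4ccc(OC)cc4)C[C@H](OC(=O)C(C)P(=O)(OCC(F)(F)F)OCC(F)(F)F)[C@@H]12
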